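If I charge substrate with two nucleophiles and want the split between target and other capture product, I look for one number in an earlier run that I can carry over, so I start from that run and from what it can and cannot see.

- alpha: substrate 20 mM; first nucleophile 30 mM; second nucleophile 15 mM; run made earlier
- flask: substrate 20 mM; first nucleophile 30.0 mM; second nucleophile 30.0 mM; time 8.0 d

- alpha (time / h: other capture product / %, target / %, substrate / %): 2.50: 11.9, 31.1, 50.1; 8.00: 20.6, 53.2, 14.9; 15.0: 23.7, 59.6, 4.0; 20.0: 24.4, 61.2, 1.2; 30.0: 25.4, 61.3, 0; 40.0: 24.7, 61.6, 0.2

(scatter of a reading: 0.3 percentage points)

* share of other capture product in other capture product plus target at 3.0 min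
* share of other capture product in other capture product plus target at 8.0 d



Between its first two readings the alpha run loses substrate at 0.220 h⁻¹, a half-life of 3.14 h. The shortest rung is 3.0 min, far below that half-life and far ahead of the first alpha reading: at the alpha pace I reckon that hardly any of the substrate in the flask has reacted by then, and no reading covers that moment.

The next rung is the hours of capture, where something stays nearly constant. I take target as the capture by first nucleophile and other capture product as the capture by second nucleophile, and I freeze an apparent selectivity factor 0.756, the logarithm of the fraction of second nucleophile not captured over the same logarithm for the first. It reads 0.744 at 2.50 h and 0.756 at 40.0 h.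

The last rung is 8.0 d, far beyond the alpha half-life, so I expect the flask to show its final split, with substrate as limiting reagent. With equal charges the factor gives a start share of 43.0%, which I carry to 3.0 min without a reading under it. Taking capture of 17.3 mM as in alpha, and letting first nucleophile fall faster than second nucleophile, I reckon 44.2% at 8.0 d.

The forecast says 42.9% (39.5% to 46.5%) and 43.9% (40.5% to 47.5%), holding that “both products appear to come from one intermediate by parallel capture”.

The flask gives 30.2% at 3.0 min, 13 percentage points under my start share, and 44.0% at 8.0 d. At 8.00 d the flask holds 9.44 mM of dormant form, made from first nucleophile with a half-life of 0.41 h by the forward step alone, longer than 3.0 min. Counting that dormant form as first nucleophile not turned into target, the factor turns the target of 50.3% into 39.9% of other capture product, against 39.5% in the flask.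

    substrate ⇌ intermediate (K = 0.0440, k = 0.840 h⁻¹)
    first nucleophile + intermediate → target (k = 390 M⁻¹ h⁻¹)
    second nucleophile + intermediate → other capture product (k = 160 M⁻¹ h⁻¹)
    first nucleophile ⇌ dormant form (K = 0.900, k = 1.70 h⁻¹)
    intermediate → side product A (k = 0.830 h⁻¹)
    substrate + intermediate → side product B (k = 13.0 M⁻¹ h⁻¹)

In the neighbour flask with 18 mM of second nucleophile, the factor turns its target of 59.2% into 28.4% of other capture product, a share of 32.4% at 8.0 d. The computed neighbour holds 28.3%, a share of 32.4%.

All runs are simulated on assumed constants, and the scatter is random.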